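**Retrosynthetic overview**
1. The C4–O ester bond is made last but one: tertiary allylic alcohol 16 plus (R)-2-methylbutanoic acid in a 1,3-transpositive acyloxylation that also sets C4 and creates the tetrasubstituted C5=C6 alkene. The side-chain OH comes from late cleavage of the citronellal isopropylidene.
2. 16 comes from enone 10 (MeMgBr addition, lactone α-methylenation, alkene cleavage); 10 comes from keto-lactone 9 by dehydrogenation.
3. Lactone ring (formed second): intramolecular oxa-Michael addition of enone acid 8, making the C7a–O bond with cis fusion.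
4. Cyclohexenone ring (formed first): organocatalytic Michael addition of methyl 4-oxobutanoate to vinyl ketone 4 (sets C3a), then aldol condensation.
5. 4 comes from (S)-citronellal, which supplies the side-chain stereocentre, by α-methylenation, MeMgBr addition and oxidation.

Assumption: (S)-citronellal and (R)-2-methylbutanoic acid are bought as single enantiomers; ring positions use 1-benzofuran-2-one numbering (C3a/C7a fusion, C4 ester, C5 side chain, C6 methyl), and the transient centres (carbinol C of 3, ring C5 of 6–9, C6 of 11–16, side-chain carbinol of 15) are carried as epimer mixtures.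

**Step 1**
Reactants: 1 (S)-citronellal
Product: 2 (3S)-3,7-dimethyl-2-methylideneoct-6-enal
Conditions: 37 % aq. CH2O, pyrrolidine (10 mol %), EtCO2H (10 mol %), iPrOH, 45 °C
Reagents that add atoms: formaldehyde, C=O
Why: Organocatalytic Mannich-type α-methylenation of an α-unbranched aldehyde (enamine plus formaldehyde iminium, then elimination) leaves the β-stereocentre untouched.

**Step 2**
Reactants: 2 (3S)-3,7-dimethyl-2-methylideneoct-6-enal
Product: 3 (4S)-4,8-dimethyl-3-methylidenenon-7-en-2-ol
Conditions: MeMgBr, Et2O, −78 to 0 °C; H2O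
Reagents that add atoms: methylmagnesium bromide, C[Mg]Br
Why: Grignard 1,2-addition to an α-substituted acrolein; the new carbinol centre is destroyed in step 3, so its configuration does not matter.

**Step 3**
Reactants: 3 (4S)-4,8-dimethyl-3-methylidenenon-7-en-2-ol
Product: 4 (4S)-4,8-dimethyl-3-methylidenenon-7-en-2-one
Conditions: MnO2 (activated), CH2Cl2, rt
Reagents that add atoms: none
Why: MnO2 oxidation of an allylic alcohol gives the α-alkyl vinyl ketone and does not touch the isolated trisubstituted alkene.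

**Step 4**
Reactants: 4 (4S)-4,8-dimethyl-3-methylidenenon-7-en-2-one; 5 methyl 4-oxobutanoate
Product: 6 methyl (3R)-3-formyl-5-[(2S)-6-methylhept-5-en-2-yl]-6-oxoheptanoate
Conditions: (R)-α,α-diphenylprolinol TMS ether (20 mol %), ethyl 3,4-dihydroxybenzoate (20 mol %), neat, 4 °C to rt
Reagents that add atoms: none
Why: Enamine-catalysed asymmetric Michael addition of an aldehyde to a vinyl ketone, in which the (R)-catalyst shields one enamine face so that the formyl-bearing carbon (later C3a) is formed as R, while the ketone α-centre set by protonation is left as a mixture because it becomes sp2 in step 6.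

**Step 5**
Reactants: 6 methyl (3R)-3-formyl-5-[(2S)-6-methylhept-5-en-2-yl]-6-oxoheptanoate
Product: 9 (3aR,7aR)-5-[(2S)-6-methylhept-5-en-2-yl]hexahydro-1-benzofuran-2,6-dione, via enone ester 7 (not isolated), via enone acid 8 (not isolated)
Conditions: TsOH·H2O (10 mol %), PhMe, 60 °C; then LiOH, THF/H2O, 0 °C; then 1 M HCl to pH 2, rt
Reagents that add atoms: lithium hydroxide, [Li+].[OH-]
Why: Acid-catalysed intramolecular aldol condensation of the methyl ketone onto the aldehyde gives the cyclohexenone, saponification frees the acid, and acid-promoted intramolecular oxa-Michael addition (5-exo-trig) closes the γ-lactone, the short tether forcing the new C7a–O bond cis to the CH2 arm (7aR).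

**Step 6**
Reactants: 9 (3aR,7aR)-5-[(2S)-6-methylhept-5-en-2-yl]hexahydro-1-benzofuran-2,6-dione
Product: 10 (3aS,7aR)-5-[(2S)-6-methylhept-5-en-2-yl]-3,3a,7,7a-tetrahydro-1-benzofuran-2,6-dione
Conditions: IBX, 4-methoxypyridine N-oxide, DMSO, 25 °C
Reagents that add atoms: none
Why: IBX dehydrogenation of the ketone through its more substituted enol (Nicolaou dehydrogenation) introduces the C4=C5 double bond without base, so the β-acyloxy ketone is not exposed to E1cB conditions and both C5 epimers converge on one enone.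

**Step 7**
Reactants: 10 (3aS,7aR)-5-[(2S)-6-methylhept-5-en-2-yl]-3,3a,7,7a-tetrahydro-1-benzofuran-2,6-dione
Product: 11 (3aS,7aR)-6-hydroxy-6-methyl-5-[(2S)-6-methylhept-5-en-2-yl]-3a,6,7,7a-tetrahydro-1-benzofuran-2(3H)-one
Conditions: MeMgBr, LaCl3·2LiCl, THF, −78 °C; H2O
Reagents that add atoms: methylmagnesium bromide, C[Mg]Br
Why: Lanthanide-promoted 1,2-addition of the Grignard reagent to the enone carbonyl outruns attack on the lactone and suppresses enolisation, and either C6 epimer is usable because this centre is ionised in step 10.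

**Step 8**
Reactants: 11 (3aS,7aR)-6-hydroxy-6-methyl-5-[(2S)-6-methylhept-5-en-2-yl]-3a,6,7,7a-tetrahydro-1-benzofuran-2(3H)-one
Product: 14 (3aR,7aR)-6-hydroxy-6-methyl-3-methylidene-5-[(2S)-6-methylhept-5-en-2-yl]-3a,6,7,7a-tetrahydro-1-benzofuran-2(3H)-one, via Mannich base 12 (not isolated), via ammonium iodide 13 (not isolated)
Conditions: LiHMDS (2.2 equiv), THF, −78 °C; CH2=NMe2+ I−, −78 to 0 °C; H2O; then MeI, CH2Cl2; then aq. NaHCO3
Reagents that add atoms: N,N-dimethylmethyleneiminium iodide (Eschenmoser's salt), C=[N+](C)C.[I-]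
Why: Eschenmoser α-methylenation (Mannich reaction of the lactone enolate, N-methylation, Hofmann-type elimination) is the standard route to an α-methylene-γ-butyrolactone, and the tertiary alkoxide is a spectator.

**Step 9**
Reactants: 14 (3aR,7aR)-6-hydroxy-6-methyl-3-methylidene-5-[(2S)-6-methylhept-5-en-2-yl]-3a,6,7,7a-tetrahydro-1-benzofuran-2(3H)-one
Product: 16 (4S)-4-[(3aR,7aR)-6-hydroxy-6-methyl-3-methylidene-2-oxo-2,3,3a,6,7,7a-hexahydro-1-benzofuran-5-yl]pentanal, via diol 15 (not isolated)
Conditions: K2OsO2(OH)4 (1 mol %), (DHQD)2PHAL (2 mol %), NMO, acetone/H2O, 0 °C; then NaIO4, rt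
Reagents that add atoms: N-methylmorpholine N-oxide, C[N+]1([O-])CCOCC1; water, O
Why: Ligand-accelerated catalytic dihydroxylation selects the electron-rich, unhindered terminal trisubstituted alkene over the hindered ring alkene and the electron-poor acrylate, and periodate glycol cleavage then gives the aldehyde, which also removes the only π-nucleophile that could trap the cation of step 10.

**Step 10**
Reactants: 16 (4S)-4-[(3aR,7aR)-6-hydroxy-6-methyl-3-methylidene-2-oxo-2,3,3a,6,7,7a-hexahydro-1-benzofuran-5-yl]pentanal; 17 (R)-2-methylbutanoic acid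
Product: 18 (3aR,4S,7aR)-6-methyl-3-methylidene-2-oxo-5-[(2S)-5-oxopentan-2-yl]-2,3,3a,4,7,7a-hexahydro-1-benzofuran-4-yl (2R)-2-methylbutanoate
Conditions: 17 (5 equiv), Ca(NTf2)2 (10 mol %), nBu4NPF6 (10 mol %), CH2Cl2, 0 °C to rt
Reagents that add atoms: none
Why: Proposed new method: a Ca(NTf2)2/nBu4NPF6-catalysed dehydrative 1,3-transpositive acyloxylation in which the Lewis acid ionises the tertiary allylic alcohol to the C4–C5–C6 allyl cation, the free acid captures it at the less hindered secondary terminus C4 on the face opposite the cis-fused lactone (C–O trans to the C3a–C3 bond, 4S), and capture at the tertiary terminus or on the wrong face is undone by re-ionisation so that both C6 epimers of 16 funnel to the most stable ester with the tetrasubstituted alkene; the closest known reactions are Lewis-acid-catalysed SN1-type substitution of allylic alcohols and the classical acid-mediated rearrangement of tertiary allylic alcohols to transposed esters (linalool to geranyl acetate), neither shown with a chiral α-branched acid as nucleophile or for stereocontrolled ester installation on such a lactone.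

**Step 11**
Reactants: 18 (3aR,4S,7aR)-6-methyl-3-methylidene-2-oxo-5-[(2S)-5-oxopentan-2-yl]-2,3,3a,4,7,7a-hexahydro-1-benzofuran-4-yl (2R)-2-methylbutanoate
Product: 19 (3aR,4S,7aR)-5-[(2S)-5-hydroxypentan-2-yl]-6-methyl-3-methylidene-2-oxo-2,3,3a,4,7,7a-hexahydro-1-benzofuran-4-yl (2R)-2-methylbutanoate
Conditions: NaBH(OAc)3, THF, 40 °C
Reagents that add atoms: none
Why: Sodium triacetoxyborohydride reduces the aldehyde chemoselectively and does not add to the α-methylene lactone or attack the esters.

**Compound list**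
1 | (S)-citronellal, (3S)-3,7-dimethyloct-6-enal | O=CC[C@@H](C)CCC=C(C)C | starting material
2 | (3S)-3,7-dimethyl-2-methylideneoct-6-enal | O=CC(=C)[C@@H](C)CCC=C(C)C | intermediate
3 | (4S)-4,8-dimethyl-3-methylidenenon-7-en-2-ol (C2 epimers) | CC(O)C(=C)[C@@H](C)CCC=C(C)C | intermediate
4 | (4S)-4,8-dimethyl-3-methylidenenon-7-en-2-one | CC(=O)C(=C)[C@@H](C)CCC=C(C)C | intermediate
5 | methyl 4-oxobutanoate | COC(=O)CCC=O | starting material
6 | methyl (3R)-3-formyl-5-[(2S)-6-methylhept-5-en-2-yl]-6-oxoheptanoate (C5 epimers) | COC(=O)C[C@H](C=O)CC(C(C)=O)[C@@H](C)CCC=C(C)C | intermediate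
7 | enone ester, methyl 2-[(1R)-5-[(2S)-6-methylhept-5-en-2-yl]-4-oxocyclohex-2-en-1-yl]acetate (C5 epimers) | COC(=O)C[C@@H]1C=CC(=O)C(C1)[C@@H](C)CCC=C(C)C | intermediate
8 | enone acid, 2-[(1R)-5-[(2S)-6-methylhept-5-en-2-yl]-4-oxocyclohex-2-en-1-yl]acetic acid (C5 epimers) | OC(=O)C[C@@H]1C=CC(=O)C(C1)[C@@H](C)CCC=C(C)C | intermediate
9 | (3aR,7aR)-5-[(2S)-6-methylhept-5-en-2-yl]hexahydro-1-benzofuran-2,6-dione (cis-fused, C5 epimers) | C1C(=O)O[C@@H]2CC(=O)C([C@@H](C)CCC=C(C)C)C[C@H]12 | intermediate
10 | (3aS,7aR)-5-[(2S)-6-methylhept-5-en-2-yl]-3,3a,7,7a-tetrahydro-1-benzofuran-2,6-dione | C1C(=O)O[C@@H]2CC(=O)C([C@@H](C)CCC=C(C)C)=C[C@H]12 | intermediate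
11 | (3aS,7aR)-6-hydroxy-6-methyl-5-[(2S)-6-methylhept-5-en-2-yl]-3a,6,7,7a-tetrahydro-1-benzofuran-2(3H)-one (C6 epimers) | C1C(=O)O[C@@H]2CC(C)(O)C([C@@H](C)CCC=C(C)C)=C[C@H]12 | intermediate
12 | Mannich base, 11 carrying CH2NMe2 at C3 (C3 epimers) | CN(C)CC1C(=O)O[C@@H]2CC(C)(O)C([C@@H](C)CCC=C(C)C)=C[C@H]12 | intermediate
13 | ammonium iodide, N-methyl quaternary salt of 12 | C[N+](C)(C)CC1C(=O)O[C@@H]2CC(C)(O)C([C@@H](C)CCC=C(C)C)=C[C@H]12.[I-] | intermediate
14 | (3aR,7aR)-6-hydroxy-6-methyl-3-methylidene-5-[(2S)-6-methylhept-5-en-2-yl]-3a,6,7,7a-tetrahydro-1-benzofuran-2(3H)-one (C6 epimers) | C=C1C(=O)O[C@@H]2CC(C)(O)C([C@@H](C)CCC=C(C)C)=C[C@H]12 | intermediate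
15 | diol, 14 with the side chain as (2S)-5,6-dihydroxy-6-methylheptan-2-yl (carbinol epimers) | C=C1C(=O)O[C@@H]2CC(C)(O)C([C@@H](C)CCC(O)C(C)(C)O)=C[C@H]12 | intermediate
16 | (4S)-4-[(3aR,7aR)-6-hydroxy-6-methyl-3-methylidene-2-oxo-2,3,3a,6,7,7a-hexahydro-1-benzofuran-5-yl]pentanal (C6 epimers) | C=C1C(=O)O[C@@H]2CC(C)(O)C([C@@H](C)CCC=O)=C[C@H]12 | intermediate
17 | (R)-2-methylbutanoic acid | CC[C@@H](C)C(=O)O | starting material
18 | (3aR,4S,7aR)-6-methyl-3-methylidene-2-oxo-5-[(2S)-5-oxopentan-2-yl]-2,3,3a,4,7,7a-hexahydro-1-benzofuran-4-yl (2R)-2-methylbutanoate | C=C1C(=O)O[C@@H]2CC(C)=C([C@@H](C)CCC=O)[C@@H](OC(=O)[C@H](C)CC)[C@H]12 | intermediate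
19 | (3aR,4S,7aR)-5-[(2S)-5-hydroxypentan-2-yl]-6-methyl-3-methylidene-2-oxo-2,3,3a,4,7,7a-hexahydro-1-benzofuran-4-yl (2R)-2-methylbutanoate | C=C1C(=O)O[C@@H]2CC(C)=C([C@@H](C)CCCO)[C@@H](OC(=O)[C@H](C)CC)[C@H]12 | target

**Step count and risks**
Total step count: 11. Longest linear sequence: 11 (1 to 19; 5 and 17 are bought).

The three steps most likely to fail:

Step 10 (the proposed new step). The allyl cation can lose a proton to give dienes that aromatise by loss of the lactone oxygen, or it can give the 4-epimer or the tertiary ester under kinetic control. The fallback uses known chemistry, sets out from 16 and comes back at 18. A Re2O7-catalysed (or Ph3SiOReO3-catalysed) 1,3-transposition of the tertiary allylic alcohol in Et2O at 0 °C, run to equilibrium, gives the secondary allylic alcohol (4S)-4-[(3aS,4S,7aR)-4-hydroxy-6-methyl-3-methylidene-2-oxo-2,3,3a,4,7,7a-hexahydro-1-benzofuran-5-yl]pentanal F6. Steglich esterification of F6 with 17 (DCC, DMAP) then gives 18. If the C4 epimer of F6 predominates, Mitsunobu esterification with 17 (inversion) gives the same 18.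

Step 6. IBX may dehydrogenate on the wrong side, or the product may lose the lactone oxygen by retro-oxa-Michael and aromatise to a phenol. The fallback fixes the regiochemistry before the lactone exists; it sets out from 6 and comes back at 10. The first stage of step 5 is stopped at enone ester 7, which is isolated. Kinetic deprotonation at the only α' position (LDA, −78 °C) and PhSeBr give the 5-(phenylselanyl) derivative of the enone ester F4. Saponification and acidification as in step 5 give the 5-(phenylselanyl) derivative of keto-lactone 9 F5. H2O2/pyridine at 0 °C then gives 10 by selenoxide syn-elimination into the ring.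

Step 4. The α-branched vinyl ketone 4 is a sluggish acceptor for enamine catalysis, and the aldehyde α-centre of 6 can epimerise. The fallback replaces the catalytic step by an auxiliary-controlled Michael addition; it sets out from 4 and comes back at 6. The imide (R)-4-benzyl-3-(4-methoxy-4-oxobutanoyl)-1,3-oxazolidin-2-one F1 (from methyl 4-chloro-4-oxobutanoate and (R)-4-benzyl-2-oxazolidinone) is converted into its chlorotitanium enolate (TiCl4, iPr2NEt, CH2Cl2, −78 °C) and added to 4 to give the Michael adduct imide F2. LiSEt exchanges the auxiliary for the S-ethyl thioester F3. Fukuyama reduction (Et3SiH, Pd/C) gives aldehyde 6.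

**Further compounds**
F1 | step 4 | (R)-4-benzyl-3-(4-methoxy-4-oxobutanoyl)-1,3-oxazolidin-2-one | COC(=O)CCC(=O)N1[C@H](Cc2ccccc2)COC1=O
F2 | step 4 | Michael adduct imide, 6 with the formyl group replaced by the (R)-4-benzyl-2-oxo-oxazolidine-3-carbonyl group | COC(=O)C[C@H](C(=O)N1[C@H](Cc2ccccc2)COC1=O)CC(C(C)=O)[C@@H](C)CCC=C(C)C
F3 | step 4 | S-ethyl thioester, 6 with the formyl group replaced by C(=O)SEt | COC(=O)C[C@H](C(=O)SCC)CC(C(C)=O)[C@@H](C)CCC=C(C)C
F4 | step 6 | 5-(phenylselanyl) derivative of enone ester 7 | COC(=O)C[C@@H]1C=CC(=O)C(C1)([Se]c2ccccc2)[C@@H](C)CCC=C(C)C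
F5 | step 6 | 5-(phenylselanyl) derivative of keto-lactone 9 | C1C(=O)O[C@@H]2CC(=O)C([Se]c3ccccc3)([C@@H](C)CCC=C(C)C)C[C@H]12
F6 | step 10 | (4S)-4-[(3aS,4S,7aR)-4-hydroxy-6-methyl-3-methylidene-2-oxo-2,3,3a,4,7,7a-hexahydro-1-benzofuran-5-yl]pentanal | C=C1C(=O)O[C@@H]2CC(C)=C([C@@H](C)CCC=O)[C@@H](O)[C@H]12
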